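## The problem

Target 21, (2R,3R,3aR,5R)-5-methoxy-3-methyl-3a-(prop-2-en-1-yl)-2-(3,4,5-trimethoxyphenyl)-3,3a,4,5-tetrahydro-1-benzofuran-6(2H)-one, is a dihydrofuran ring (O1, C2, C3, C3a, C7a) fused through the C3a–C7a bond to a cyclohexenone ring (C3a, C4, C5, C6, C7, C7a); this benzofuran numbering is kept for all intermediates. The unit O1–C7a=C7–C6=O is a vinylogous ester, that is, a cyclohexane-1,3-dione whose C7a oxygen is tied back to the benzylic carbon C2. Four stereocentres are present: C2 (aryl), C3 (methyl), the all-carbon quaternary C3a (allyl) and C5 (methoxy), with aryl trans to methyl, methyl cis to allyl and methoxy trans to allyl. Only C2 needs an external source of chirality: on a five-membered ring C2 can direct C3 (addition anti to the aryl group), C3 can direct C3a (a planar C3a reacts anti to the neighbouring methyl group), and C5, α to the ketone, can be left to equilibrate. The order in which the two carbon groups reach C3a therefore decides its configuration: the group that arrives last ends up trans to methyl, and that must be C4, not allyl. Fragile features are the vinylogous ester and the benzylic C2–O1 bond (acid), the 1,5-diene formed by the allyl group and C7=C7a (Cope rearrangement on strong heating), the terminal alkene (radicals, hydrogenation) and the electron-rich arene (strong oxidants), so the last steps must be mild and non-oxidative. The feature that opens the route: if C7a is read as a lactone carbonyl, O1, C2, C3, C3a and C7a form a γ-butyrolactone in which the methyl carbon on C3 and the allylic CH2 on C3a are cis on adjacent ring atoms. With C3 and C3a they are the four sp3 atoms of a cyclohexene cis-fused to the lactone, the retron of a butenolide Diels–Alder reaction, and the ring alkene can later be cut to leave a one-carbon and a three-carbon substituent.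

## Retrosynthesis

**21 ⇒ 20 ⇒ 19 ⇒ 18.** C5 is first relaxed to the epimer mixture 20. The O1–C7a enol ether is then read as the dehydrated form of hydroxy dione 19, and the C7–C7a bond is cut (intramolecular Claisen condensation) to give keto lactone 18. Cutting O1–C7a alone would leave the carbocycle and its quaternary centre to be made some other way, and cutting C3a–C7a with C4–C5 would need a cycloaddition onto an unactivated alkene. The C7–C7a cut instead turns C7a into a lactone carbonyl and reduces the whole carbocycle to a four-carbon side chain on a γ-butyrolactone. Forward, a methyl ketone enolate must acylate a hindered lactone carbonyl, 19 must close under acid mild enough to spare the benzylic ether, and C5 must settle in the epimer with an equatorial methoxy group.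

**18 ⇒ 15 + 17 (17 ⇒ 16).** The C3a–C4 bond is cut (Michael addition of the lactone enolate of 15 to 3-methoxybut-3-en-2-one 17). The neighbouring option, allylating last, would place allyl trans to methyl, because either electrophile enters anti to the C3 methyl group; allyl must therefore already sit on C3a. Lactone 15 carries only two stereocentres that matter (C3a is planarised), and enone 17 comes in one step from the commercial ketal 16. Forward, a tetrasubstituted enolate must add 1,4 to an α-methoxy enone, anti to methyl.

**15 ⇒ 14 ⇒ 13 ⇒ 11 ⇒ 9.** No skeletal bond of the target is cut here. The terminal alkene of 15 is traced to aldehyde 14 (Wittig methylenation), masked as acetal 13, and the C3 methyl group to the acetic acid arm of 11 (radical decarboxylation via ester 12). Aldehyde and acid carbons are then rejoined as the silyl enol ether C=C of bicycle 9 (ozonolysis via aldehyde acid 10). This reconnection makes both substituents the remains of one ring, so that a single cycloaddition can deliver them. Forward, the ozonolysis must tell the two arms apart (the enol ether does this), and decarboxylation must come before olefination, since a primary radical on the C3 arm would otherwise cyclise 5-exo onto the allyl alkene.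

**9 ⇒ 7 + 8.** The C3–CH2 and C3a–CH2 bonds are cut (retro-Diels–Alder) to butenolide 7 and the commercial siloxydiene 8. Against the stepwise alternative (conjugate addition of methyl, then enolate allylation), this cut forms both bonds in one neutral, stereospecific step, and no organometallic base meets the racemisable butenolide. The precursor has a single stereocentre. Forward, the diene must add anti to the aryl group, with the siloxy-substituted terminus on the lactone β-carbon, and without loss of configuration at C2. The cis fusion of 9 is a consequence of the mechanism; C3a is finally fixed in the Michael step.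

**7 ⇒ 6 ⇒ 4 + 5; 4 ⇒ 3 ⇒ 1 + 2.** The C3=C3a alkene is cut (ring-closing metathesis of acrylate 6), then the ester C–O bond (alcohol 4 plus acryloyl chloride 5), then the C2–vinyl bond (aldehyde 1 plus vinylmagnesium bromide 2, giving racemate 3). All pieces are commodity chemicals, and the one absolute stereocentre comes from a Sharpless kinetic resolution of 3. The price is half of the material at the second step, where it is cheapest.

## Roads not taken

**Alternative 1:** Both rings are cut at once, at C3a–C7a and C4–C5. The precursor is the oxygen-tethered triene A2, the (1E)-3-(tert-butyldimethylsilyloxy)-4-methoxybuta-1,3-dienyl ether of (1R,2R)-2-methyl-3-methylidene-1-(3,4,5-trimethoxyphenyl)hex-5-en-1-ol. On heating, the diene (C7a, C7, C6, C5) would add across the C3a=C4 methylidene group to give the cis-fused silyl enol ether A1, and a Saegusa oxidation with Pd(OAc)2 would install C7=C7a and finish 21.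
- Merits: the furan ring, the carbocycle, the quaternary centre and C5 would all arise in one step, and only one step would follow. After its key step this is the shortest road of all.
- Weak points: diene and dienophile are both electron-rich, and the dienophile is an unactivated 1,1-disubstituted alkene, so only the tether helps. The temperatures needed threaten the bis-enol-ether diene (silyl migration, loss of geometry). C5 depends on the geometry of the methoxy-bearing diene terminus and on endo/exo preference, and the facial choice at C3a rests on a single methyl group in the tether. A2 itself needs an anti-configured homoallylic alcohol and O-dienylation of a hindered benzylic alcohol.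
- Comparison: the chosen plan is longer after its cycloaddition, but that cycloaddition is electronically matched (electron-poor butenolide, electron-rich diene), and each stereocentre is set by a separate, established substrate-control element.

**Alternative 2:** Only the O1–C7a bond is cut. The precursor is the 4,4-disubstituted cyclohexa-2,5-dienone A4; under a chiral BINOL-derived phosphoric acid its C2 hydroxyl would add 5-exo-trig to one of the two diastereotopic enone β-carbons, giving the cis-fused tetrahydrobenzofuranone A3.
- Merits: the controller is catalytic, and the quaternary carbon needs no stereoselective alkylation, since it is prochiral until the ring closes. In this respect the road is better than the chosen one.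
- Weak points: A4 already carries C2 and C3, so the catalyst must cooperate with, or override, the substrate bias. A4 requires para-selective alkylative dearomatisation of a phenol bearing a branched benzylic chain. A3 has the wrong oxidation pattern (C4=C5 unsaturated, C7–C7a saturated, no C5 oxygen), so conjugate reduction, regioselective α-oxygenation at C5 rather than C7, methylation and dehydrogenation would follow, all on a β-alkoxy ketone prone to retro-oxa-Michael opening.
- Comparison: the chosen plan reaches the correct oxidation state directly in its Claisen closure and has to set against Alternative 2 only the loss of material in the resolution.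

**Alternative 3:** The C3–CH3 and C3a–C4 bonds are cut on the α-allyl butenolide A6. Lithium dimethylcuprate with chlorotrimethylsilane would add methyl to C3 anti to the aryl group, and the resulting silyl ketene acetal would be trapped at C3a by enone 17 under TiCl4 to give keto lactone A5. A5 is one C5 epimer of compound 18, so the end game would be step 12 of the chosen route.
- Merits: methyl arrives as methyl, with no excision of a carbon, no ozonolysis and no protecting group. In step count this is the better road, by roughly four steps.
- Weak points: the trisubstituted alkene of A6 is a poor cuprate acceptor. The basic cuprate with a silyl chloride can instead silylate the acidic C2 position to an aromatic 2-siloxyfuran and erase the only external stereocentre. The one-pot Lewis-acid trapping must work in the presence of copper and lithium salts. A6 is not trivially made, since metathesis of a 2-allylacrylate can also close a seven-membered ring onto the allyl alkene.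
- Comparison: the chosen plan forms the C3 and C3a bonds under neutral thermal conditions in a pericyclic step of known facial preference and passes through a rigid bicycle whose relative configuration is easy to secure. Both roads meet at the same lactone enolate, so the cuprate chemistry remains available as the fallback for the key step.

Key step: step 5

## Route

Assumption: of the two C5 epimers of the bicyclic enone, the one with the methoxy group equatorial and trans to the pseudo-axial C3a allyl group (the target) is taken to be the more stable, so that base equilibration converges on it.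

Step 1
Reactants: 1 3,4,5-trimethoxybenzaldehyde; 2 vinylmagnesium bromide
Product: 3 (RS)-1-(3,4,5-trimethoxyphenyl)prop-2-en-1-ol
Conditions: CH2=CHMgBr (1.2 equiv), THF, 0 °C; sat. aq NH4Cl
Reagents that add atoms: none
Why: Grignard 1,2-addition of the vinyl nucleophile to a non-enolisable aromatic aldehyde gives the secondary allylic alcohol; the product is racemic and C2 is resolved in step 2.

Step 2
Reactants: 3 (RS)-1-(3,4,5-trimethoxyphenyl)prop-2-en-1-ol
Product: 4 (R)-1-(3,4,5-trimethoxyphenyl)prop-2-en-1-ol
Conditions: Ti(OiPr)4 (0.1 equiv), D-(−)-diisopropyl tartrate (0.15 equiv), t-BuOOH (0.6 equiv), 4 Å MS, CH2Cl2, −20 °C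
Reagents that add atoms: none
Why: Sharpless kinetic resolution: the Ti(OiPr)4–D-(−)-tartrate–hydroperoxide complex should epoxidise the (S)-alcohol much faster than the (R)-alcohol, so running just past half conversion leaves the (R)-enantiomer, which is separated from the polar epoxy alcohol. This step sets C2 of the target; for an aryl vinyl carbinol the D-tartrate is the ligand that spares the (R)-enantiomer.

Step 3
Reactants: 4 (R)-1-(3,4,5-trimethoxyphenyl)prop-2-en-1-ol; 5 acryloyl chloride
Product: 6 (1R)-1-(3,4,5-trimethoxyphenyl)prop-2-en-1-yl prop-2-enoate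
Conditions: Et3N, DMAP (cat.), CH2Cl2, −20 → 0 °C
Reagents that add atoms: none
Why: DMAP-catalysed O-acylation of a secondary alcohol with an acid chloride; the C–O bond at the stereocentre is not broken, and low temperature with immediate use suppresses ionisation or allylic transposition of the benzylic ester.

Step 4
Reactants: 6 (1R)-1-(3,4,5-trimethoxyphenyl)prop-2-en-1-yl prop-2-enoate
Product: 7 (5R)-5-(3,4,5-trimethoxyphenyl)furan-2(5H)-one
Conditions: second-generation Grubbs catalyst RuCl2(=CHPh)(PCy3)(H2IMes) (5 mol %), CH2Cl2 (0.01 M), 40 °C
Reagents that add atoms: none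
Why: Ring-closing metathesis: the ruthenium carbene loads onto the electron-rich allylic alkene and closes onto the acrylate, releasing ethene and forming the five-membered α,β-unsaturated lactone. No base is present, so the acidic hydrogen at C2, and with it the stereocentre, is preserved.

Step 5
Reactants: 7 (5R)-5-(3,4,5-trimethoxyphenyl)furan-2(5H)-one; 8 2-(trimethylsilyloxy)buta-1,3-diene
Product: 9 (3R,3aR,7aS)-3-(3,4,5-trimethoxyphenyl)-5-(trimethylsilyloxy)-3a,4,7,7a-tetrahydro-2-benzofuran-1(3H)-one (cis-fused, aryl trans to both ring-fusion CH2 groups)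
Conditions: 8 (5 equiv), BHT (cat.), toluene, sealed tube, 170 °C; volatiles removed, crude 9 used directly
Reagents that add atoms: none
Why: A concerted, suprafacial, normal-electron-demand [4+2] cycloaddition (Diels–Alder reaction) joins the electron-poor C3=C3a alkene of 7 to the electron-rich diene 8; the closest known reaction type is the thermal cycloaddition of 5-substituted furan-2(5H)-ones with butadiene and 2-siloxybutadienes. One ring closes, the cyclohexene, by simultaneous formation of the C3–CH2 and C3a–CH2 bonds, and because both bonds form on one face of a ring alkene the new ring is necessarily cis-fused to the lactone. The new stereocentre at C3 (C3a of 9, R) is controlled by the C2 aryl group, which blocks one face of the flat butenolide so that the diene adds anti to it; the stereocentre at C3a (C7a of 9, S) follows from the cis fusion. The step needs facial and regioselectivity: the facial bias comes from the aryl group directly on the ring, and the regiochemistry from pairing the diene terminus next to the siloxy carbon (largest HOMO coefficient) with the lactone β-carbon C3 (largest LUMO coefficient), which places the siloxy carbon on the C3 arm. Endo/exo selectivity is irrelevant because the diene termini are unsubstituted. Base-free thermal conditions are chosen because the hydrogen at C2 of 7 is acidic and a Lewis acid would desilylate the diene; excess diene and a radical inhibitor offset the modest dienophilicity of the butenolide.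

Step 6
Reactants: 9 (3R,3aR,7aS)-3-(3,4,5-trimethoxyphenyl)-5-(trimethylsilyloxy)-3a,4,7,7a-tetrahydro-2-benzofuran-1(3H)-one
Product: 11 [(2R,3R,4S)-4-(2,2-dimethoxyethyl)-5-oxo-2-(3,4,5-trimethoxyphenyl)oxolan-3-yl]acetic acid, via aldehyde acid 10 (not isolated)
Conditions: O3, CH2Cl2/MeOH, −78 °C (Sudan Red 7B end point); Me2S, −78 °C → rt; then HC(OMe)3, PPTS (cat.), rt
Reagents that add atoms: ozone, [O-][O+]=O; trimethyl orthoformate, COC(OC)OC
Why: Ozone should cleave the electron-rich silyl enol ether far faster than the trialkoxyarene (the dye marks the end point), giving a silyl ester on the C3 arm, methanolysed to the acid, and after Me2S reduction an aldehyde on the C3a arm. Orthoformate with PPTS then acetalises only the aldehyde, since esterification of the acid is slow at room temperature; no stereocentre is touched.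

Step 7
Reactants: 11 [(2R,3R,4S)-4-(2,2-dimethoxyethyl)-5-oxo-2-(3,4,5-trimethoxyphenyl)oxolan-3-yl]acetic acid
Product: 13 (3S,4R,5R)-3-(2,2-dimethoxyethyl)-4-methyl-5-(3,4,5-trimethoxyphenyl)oxolan-2-one, via thiohydroxamate ester 12 (not isolated)
Conditions: 1-hydroxypyridine-2(1H)-thione, DCC, DMAP (cat.), CH2Cl2, rt, dark; then t-BuSH, hν (tungsten lamp), rt
Reagents that add atoms: none
Why: Barton reductive decarboxylation: the O-acyl thiohydroxamate 12 fragments under visible light to CO2 and the primary radical on the C3 arm, which takes hydrogen from t-BuSH to leave the C3 methyl group. The radical centre is not a stereocentre, the aldehyde is masked as the acetal, and because the allyl alkene does not yet exist no 5-exo radical cyclisation can occur.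

Step 8
Reactants: 13 (3S,4R,5R)-3-(2,2-dimethoxyethyl)-4-methyl-5-(3,4,5-trimethoxyphenyl)oxolan-2-one
Product: 14 [(3S,4R,5R)-4-methyl-2-oxo-5-(3,4,5-trimethoxyphenyl)oxolan-3-yl]acetaldehyde
Conditions: 1 M aq HCl, THF, rt
Reagents that add atoms: water, O
Why: Acid-catalysed hydrolysis of a dimethyl acetal to the aldehyde; the lactone and the aryl methyl ethers are stable to dilute acid at room temperature.

Step 9
Reactants: 14 [(3S,4R,5R)-4-methyl-2-oxo-5-(3,4,5-trimethoxyphenyl)oxolan-3-yl]acetaldehyde
Product: 15 (3S,4R,5R)-4-methyl-3-(prop-2-en-1-yl)-5-(3,4,5-trimethoxyphenyl)oxolan-2-one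
Conditions: Ph3PCH3Br, KN(SiMe3)2, THF, 0 °C; then 14, −78 → 0 °C
Reagents that add atoms: methyltriphenylphosphonium bromide, C[P+](c1ccccc1)(c1ccccc1)c1ccccc1.[Br-]
Why: Wittig methylenation converts the CH2CHO arm into the allyl group; the non-stabilised ylide reacts with the aldehyde at low temperature and leaves the lactone carbonyl alone. Any epimerisation at C3a by the basic ylide is of no consequence because this centre is planarised in step 11.

Step 10
Reactants: 16 3,3-dimethoxybutan-2-one
Product: 17 3-methoxybut-3-en-2-one
Conditions: TsOH·H2O (cat.), hydroquinone (cat.), 140 °C, MeOH distilled off; then distillation under reduced pressure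
Reagents that add atoms: none
Why: Acid-catalysed elimination of methanol from a ketone dimethyl acetal gives the methyl enol ether; only the methyl group offers β-hydrogens, so a single alkene can form, distillation of methanol drives the reaction and hydroquinone prevents polymerisation.

Step 11
Reactants: 15 (3S,4R,5R)-4-methyl-3-(prop-2-en-1-yl)-5-(3,4,5-trimethoxyphenyl)oxolan-2-one; 17 3-methoxybut-3-en-2-one
Product: 18 (3R,4R,5R)-3-[(2RS)-2-methoxy-3-oxobutyl]-4-methyl-3-(prop-2-en-1-yl)-5-(3,4,5-trimethoxyphenyl)oxolan-2-one
Conditions: LiN(iPr)2, THF, −78 °C; then 17, −78 → −30 °C; AcOH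
Reagents that add atoms: none
Why: Michael addition of a lithium lactone enolate to an enone: the fully substituted, hindered enolate should prefer 1,4-addition to the unsubstituted β-carbon, any 1,2-adduct reverting on warming, and lithium chelation by the carbonyl and methoxy oxygens of 17 assists. C3a is set by the neighbouring C3 methyl group, anti to which the acceptor approaches, so the new chain is trans and the allyl group cis to methyl; C5 forms as a mixture and is settled in step 12.

Step 12
Reactants: 18 (3R,4R,5R)-3-[(2RS)-2-methoxy-3-oxobutyl]-4-methyl-3-(prop-2-en-1-yl)-5-(3,4,5-trimethoxyphenyl)oxolan-2-one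
Product: 21 (2R,3R,3aR,5R)-5-methoxy-3-methyl-3a-(prop-2-en-1-yl)-2-(3,4,5-trimethoxyphenyl)-3,3a,4,5-tetrahydro-1-benzofuran-6(2H)-one, via hydroxy dione 19 (not isolated), via C5 epimer mixture 20 (not isolated)
Conditions: KOtBu (2.2 equiv), THF, 0 °C → rt; AcOH; PPTS (cat.), toluene, 60 °C; then KOtBu (cat.), t-BuOH, rt
Reagents that add atoms: none
Why: Intramolecular Claisen condensation (the ring-closing half of the Michael–Claisen route to cyclohexane-1,3-diones): the methyl ketone enolate C7 attacks the lactone carbonyl C7a in a six-membered closure, the benzylic alkoxide is expelled and the stable dionate of 19 pulls the equilibrium; mild acid then closes the five-membered O1–C7a enol ether with loss of water. Catalytic tert-butoxide finally equilibrates C5 through the enolate: the dihydrofuran ring holds C3 near the enone plane and forces the allyl group pseudo-axial, so the epimer with the methoxy group equatorial and trans to allyl (21) is expected to predominate over the one with a 1,3-diaxial methoxy/allyl contact.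

## Compound list

1 | 3,4,5-trimethoxybenzaldehyde | COc1cc(C=O)cc(OC)c1OC | starting material
2 | vinylmagnesium bromide | C=C[Mg]Br | starting material
3 | (RS)-1-(3,4,5-trimethoxyphenyl)prop-2-en-1-ol | C=CC(O)c1cc(OC)c(OC)c(OC)c1 | intermediate
4 | (R)-1-(3,4,5-trimethoxyphenyl)prop-2-en-1-ol | C=C[C@@H](O)c1cc(OC)c(OC)c(OC)c1 | intermediate
5 | acryloyl chloride (prop-2-enoyl chloride) | C=CC(=O)Cl | starting material
6 | (1R)-1-(3,4,5-trimethoxyphenyl)prop-2-en-1-yl prop-2-enoate | C=C[C@@H](OC(=O)C=C)c1cc(OC)c(OC)c(OC)c1 | intermediate
7 | (5R)-5-(3,4,5-trimethoxyphenyl)furan-2(5H)-one | O=C1C=C[C@H](c2cc(OC)c(OC)c(OC)c2)O1 | intermediate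
8 | 2-(trimethylsilyloxy)buta-1,3-diene | C=CC(=C)O[Si](C)(C)C | starting material
9 | (3R,3aR,7aS)-3-(3,4,5-trimethoxyphenyl)-5-(trimethylsilyloxy)-3a,4,7,7a-tetrahydro-2-benzofuran-1(3H)-one | O=C1O[C@@H](c3cc(OC)c(OC)c(OC)c3)[C@@H]2CC(O[Si](C)(C)C)=CC[C@H]12 | intermediate
10 | [(2R,3R,4S)-5-oxo-4-(2-oxoethyl)-2-(3,4,5-trimethoxyphenyl)oxolan-3-yl]acetic acid | O=C1O[C@@H](c2cc(OC)c(OC)c(OC)c2)[C@H](CC(=O)O)[C@@H]1CC=O | intermediate
11 | [(2R,3R,4S)-4-(2,2-dimethoxyethyl)-5-oxo-2-(3,4,5-trimethoxyphenyl)oxolan-3-yl]acetic acid | O=C1O[C@@H](c2cc(OC)c(OC)c(OC)c2)[C@H](CC(=O)O)[C@@H]1CC(OC)OC | intermediate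
12 | 2-thioxopyridin-1(2H)-yl [(2R,3R,4S)-4-(2,2-dimethoxyethyl)-5-oxo-2-(3,4,5-trimethoxyphenyl)oxolan-3-yl]acetate | O=C1O[C@@H](c2cc(OC)c(OC)c(OC)c2)[C@H](CC(=O)ON3C=CC=CC3=S)[C@@H]1CC(OC)OC | intermediate
13 | (3S,4R,5R)-3-(2,2-dimethoxyethyl)-4-methyl-5-(3,4,5-trimethoxyphenyl)oxolan-2-one | O=C1O[C@@H](c2cc(OC)c(OC)c(OC)c2)[C@H](C)[C@@H]1CC(OC)OC | intermediate
14 | [(3S,4R,5R)-4-methyl-2-oxo-5-(3,4,5-trimethoxyphenyl)oxolan-3-yl]acetaldehyde | O=C1O[C@@H](c2cc(OC)c(OC)c(OC)c2)[C@H](C)[C@@H]1CC=O | intermediate
15 | (3S,4R,5R)-4-methyl-3-(prop-2-en-1-yl)-5-(3,4,5-trimethoxyphenyl)oxolan-2-one | C=CC[C@@H]1C(=O)O[C@@H](c2cc(OC)c(OC)c(OC)c2)[C@@H]1C | intermediate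
16 | 3,3-dimethoxybutan-2-one | CC(=O)C(C)(OC)OC | starting material
17 | 3-methoxybut-3-en-2-one | C=C(OC)C(C)=O | intermediate
18 | (3R,4R,5R)-3-[(2RS)-2-methoxy-3-oxobutyl]-4-methyl-3-(prop-2-en-1-yl)-5-(3,4,5-trimethoxyphenyl)oxolan-2-one | C=CC[C@]1(CC(OC)C(C)=O)C(=O)O[C@@H](c2cc(OC)c(OC)c(OC)c2)[C@@H]1C | intermediate
19 | (4R,6RS)-4-[(1R,2R)-1-hydroxy-1-(3,4,5-trimethoxyphenyl)propan-2-yl]-6-methoxy-4-(prop-2-en-1-yl)cyclohexane-1,3-dione | C=CC[C@@]1(CC(OC)C(=O)CC1=O)[C@@H](C)[C@@H](O)c1cc(OC)c(OC)c(OC)c1 | intermediate
20 | (2R,3R,3aR,5RS)-5-methoxy-3-methyl-3a-(prop-2-en-1-yl)-2-(3,4,5-trimethoxyphenyl)-3,3a,4,5-tetrahydro-1-benzofuran-6(2H)-one | C=CC[C@]12CC(OC)C(=O)C=C1O[C@@H](c1cc(OC)c(OC)c(OC)c1)[C@@H]2C | intermediate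
21 | (2R,3R,3aR,5R)-5-methoxy-3-methyl-3a-(prop-2-en-1-yl)-2-(3,4,5-trimethoxyphenyl)-3,3a,4,5-tetrahydro-1-benzofuran-6(2H)-one | C=CC[C@]12C[C@@H](OC)C(=O)C=C1O[C@@H](c1cc(OC)c(OC)c(OC)c1)[C@@H]2C | target

## Step count and least certain steps

Total step count: 12. Longest linear sequence: 11 steps (steps 1–9, 11 and 12); step 10 is a one-step side branch.

**Step 5 (key step).** The butenolide is only a moderate dienophile, so the cycloaddition may be slow enough for the diene to be lost by polymerisation. Regiocontrol by a single 2-siloxy group may be incomplete, and the minor adduct would carry the acid and aldehyde on exchanged arms. Prolonged heating may also erode the configuration at C2 through enolisation to a 2-hydroxyfuran. Fallback: from 7, conjugate addition of Me2CuLi with Me3SiCl in THF at −78 °C, anti to the aryl group, would give (4R,5R)-4-methyl-5-(3,4,5-trimethoxyphenyl)oxolan-2-one F1. Deprotonation with LiN(iPr)2 and alkylation with allyl bromide, anti to methyl, would give (3R,4R,5R)-4-methyl-3-(prop-2-en-1-yl)-5-(3,4,5-trimethoxyphenyl)oxolan-2-one F2, the C3a epimer of 15. F2 gives the same enolate as 15, so under the conditions of step 11 the fallback rejoins the route at 18.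

**Step 11.** The α-methoxy group donates into the alkene of 17 and lowers its electrophilicity, so 1,2-addition or anionic polymerisation of the enone may outrun conjugate addition. Facial selectivity may also be eroded because the C2 aryl group lies on the face of attack. Fallback: from 15, LiN(iPr)2 and Me3SiCl would give the silyl ketene acetal trimethyl{[(4R,5R)-4-methyl-3-(prop-2-en-1-yl)-5-(3,4,5-trimethoxyphenyl)-4,5-dihydrofuran-2-yl]oxy}silane F3. A Mukaiyama–Michael addition of F3 to 17 with TiCl4 in CH2Cl2 at −78 °C (the enone activated by chelation, the nucleophile neutral) returns to the route at 18.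

**Step 12.** Under tert-butoxide the ketone may enolise toward the methoxy-bearing C5 rather than the methyl group, opening a retro-Michael loss of the side chain. Acylation of the lactone carbonyl next to the quaternary centre may be slow, and the C5 equilibrium may be less one-sided than assumed. Fallback: the methoxy group is left out of the annulation and C5 is set kinetically.
- From 15, the silyl ketene acetal F3 and but-3-en-2-one with TiCl4 would give (3S,4R,5R)-4-methyl-3-(3-oxobutyl)-3-(prop-2-en-1-yl)-5-(3,4,5-trimethoxyphenyl)oxolan-2-one F4.
- KOtBu followed by PPTS, as in step 12, would give (2R,3R,3aS)-3-methyl-3a-(prop-2-en-1-yl)-2-(3,4,5-trimethoxyphenyl)-3,3a,4,5-tetrahydro-1-benzofuran-6(2H)-one F5.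
- Kinetic enolisation at C5 with LiN(iPr)2 and oxidation with 2-(phenylsulfonyl)-3-phenyloxaziridine, which enters anti to the pseudo-axial allyl group, would give (2R,3R,3aR,5R)-5-hydroxy-3-methyl-3a-(prop-2-en-1-yl)-2-(3,4,5-trimethoxyphenyl)-3,3a,4,5-tetrahydro-1-benzofuran-6(2H)-one F6.
- O-methylation with Me3OBF4 and 1,8-bis(dimethylamino)naphthalene arrives at 21.

**Step 6.** Ozone may over-oxidise the trimethoxyphenyl ring, the silyl enol ether may be solvolysed to the ketone before it is cleaved, and the acid may be partly esterified during acetalisation. Fallback: from 9, dihydroxylation of the silyl enol ether with OsO4 (cat.) and N-methylmorpholine N-oxide would give (3R,3aR,7aS)-6-hydroxy-3-(3,4,5-trimethoxyphenyl)hexahydro-2-benzofuran-1,5-dione F7. Cleavage of this α-hydroxy ketone with NaIO4 in aqueous THF gives the acid on the C3 arm and the aldehyde on the C3a arm, returning to the route at 10, which is acetalised to 11 as before.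

**Step 2.** Epoxidation of a monosubstituted alkene is slow, so discrimination between the enantiomers may be modest, and the titanium Lewis acid may ionise the electron-rich benzylic alcohol. Fallback: from 3, acylation with vinyl acetate catalysed by immobilised lipase B from Candida antarctica, which by the usual enantiopreference of lipases for aryl carbinols acylates the (R)-enantiomer, would give (1R)-1-(3,4,5-trimethoxyphenyl)prop-2-en-1-yl acetate F8. After separation from the unreacted (S)-alcohol, methanolysis with K2CO3 in MeOH returns to the route at 4.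

## Further compounds

F1 | step 5 | (4R,5R)-4-methyl-5-(3,4,5-trimethoxyphenyl)oxolan-2-one | C1C(=O)O[C@@H](c2cc(OC)c(OC)c(OC)c2)[C@@H]1C
F2 | step 5 | (3R,4R,5R)-4-methyl-3-(prop-2-en-1-yl)-5-(3,4,5-trimethoxyphenyl)oxolan-2-one | C=CC[C@H]1C(=O)O[C@@H](c2cc(OC)c(OC)c(OC)c2)[C@@H]1C
F3 | step 11 | trimethyl{[(4R,5R)-4-methyl-3-(prop-2-en-1-yl)-5-(3,4,5-trimethoxyphenyl)-4,5-dihydrofuran-2-yl]oxy}silane | C=CCC1=C(O[Si](C)(C)C)O[C@@H](c2cc(OC)c(OC)c(OC)c2)[C@@H]1C
F4 | step 12 | (3S,4R,5R)-4-methyl-3-(3-oxobutyl)-3-(prop-2-en-1-yl)-5-(3,4,5-trimethoxyphenyl)oxolan-2-one | C=CC[C@]1(CCC(C)=O)C(=O)O[C@@H](c2cc(OC)c(OC)c(OC)c2)[C@@H]1C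
F5 | step 12 | (2R,3R,3aS)-3-methyl-3a-(prop-2-en-1-yl)-2-(3,4,5-trimethoxyphenyl)-3,3a,4,5-tetrahydro-1-benzofuran-6(2H)-one | C=CC[C@]12CCC(=O)C=C1O[C@@H](c1cc(OC)c(OC)c(OC)c1)[C@@H]2C
F6 | step 12 | (2R,3R,3aR,5R)-5-hydroxy-3-methyl-3a-(prop-2-en-1-yl)-2-(3,4,5-trimethoxyphenyl)-3,3a,4,5-tetrahydro-1-benzofuran-6(2H)-one | C=CC[C@]12C[C@@H](O)C(=O)C=C1O[C@@H](c1cc(OC)c(OC)c(OC)c1)[C@@H]2C
F7 | step 6 | (3R,3aR,7aS)-6-hydroxy-3-(3,4,5-trimethoxyphenyl)hexahydro-2-benzofuran-1,5-dione (C6 epimers) | O=C1O[C@@H](c3cc(OC)c(OC)c(OC)c3)[C@@H]2CC(=O)C(O)C[C@H]12
F8 | step 2 | (1R)-1-(3,4,5-trimethoxyphenyl)prop-2-en-1-yl acetate | C=C[C@@H](OC(C)=O)c1cc(OC)c(OC)c(OC)c1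
A1 | alternative 1 | cis-fused 3a-allyl-6-(tert-butyldimethylsilyloxy)-5-methoxy-3-methyl-2-(3,4,5-trimethoxyphenyl)-2,3,3a,4,5,7a-hexahydro-1-benzofuran | C=CC[C@]12C[C@@H](OC)C(O[Si](C)(C)C(C)(C)C)=C[C@H]1O[C@@H](c1cc(OC)c(OC)c(OC)c1)[C@@H]2C
A2 | alternative 1 | (1R,2R)-2-methyl-3-methylidene-1-(3,4,5-trimethoxyphenyl)hex-5-en-1-yl (1E)-3-(tert-butyldimethylsilyloxy)-4-methoxybuta-1,3-dien-1-yl ether | C=CCC(=C)[C@@H](C)[C@H](c1cc(OC)c(OC)c(OC)c1)O/C=C/C(O[Si](C)(C)C(C)(C)C)=COC
A3 | alternative 2 | cis-fused 3a-allyl-3-methyl-2-(3,4,5-trimethoxyphenyl)-3,3a,7,7a-tetrahydro-1-benzofuran-6(2H)-one | C=CC[C@]12C=CC(=O)C[C@H]1O[C@@H](c1cc(OC)c(OC)c(OC)c1)[C@@H]2C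
A4 | alternative 2 | 4-[(1R,2R)-1-hydroxy-1-(3,4,5-trimethoxyphenyl)propan-2-yl]-4-(prop-2-en-1-yl)cyclohexa-2,5-dien-1-one | C=CCC1(C=CC(=O)C=C1)[C@@H](C)[C@@H](O)c1cc(OC)c(OC)c(OC)c1
A5 | alternative 3 | (3R,4R,5R)-3-[(2R)-2-methoxy-3-oxobutyl]-4-methyl-3-(prop-2-en-1-yl)-5-(3,4,5-trimethoxyphenyl)oxolan-2-one | C=CC[C@]1(C[C@@H](OC)C(C)=O)C(=O)O[C@@H](c2cc(OC)c(OC)c(OC)c2)[C@@H]1C
A6 | alternative 3 | (5R)-3-(prop-2-en-1-yl)-5-(3,4,5-trimethoxyphenyl)furan-2(5H)-one | C=CCC1=C[C@H](c2cc(OC)c(OC)c(OC)c2)OC1=O
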